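**Retrosynthetic overview**
1. Target ⇐ silyl-to-acetyl exchange at C12 ⇐ acetoxy-dihydrofuran (ring D), closed by O-attack of a fluoride-released C16 enolate on the C15 aldehyde and trapped with Ac2O.
2. C11 and C15 aldehydes ⇐ one double oxidation of a diol; C11–OH ⇐ hydroboration of the exocyclic C9=C11 alkene left by the key step.
3. Key bond C8–C14 (quaternary C8 next to C14) ⇐ Ireland–Claisen [3,3] shift of the silyl ketene acetal of a drim-8-en-11-yl β,γ-unsaturated ester.
4. That ester ⇐ phosphonoacetate olefination of bis-silyloxyacetone, then deconjugation (which raises C16 to the enol-ether level); drim-8-en-11-ol ⇐ sclareolide via lactol, enol ether, ozonolysis/β-elimination and reduction.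
5. Ring order: rings A and B come intact from sclareolide; ring D is the only ring built, at the penultimate step.

Assumption: positions are numbered as in spongianes (C8 carries the 8β-methyl, C11 sits on C9, side chain C14, C15, C13, C12, C16); the bis-silyloxy ketone and the phosphonoacetic acid are taken as commercial; TBS = tert-butyldimethylsilyl, DCC = N,N'-dicyclohexylcarbodiimide, DMAP = 4-(dimethylamino)pyridine, DBU = 1,8-diazabicyclo[5.4.0]undec-7-ene, DMPU = N,N'-dimethylpropyleneurea, 9-BBN = 9-borabicyclo[3.3.1]nonane, TASF = tris(dimethylamino)sulfonium difluorotrimethylsilicate.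

**Step 1**
Reactants: 1 (+)-sclareolide
Product: 2 sclareolide lactol
Conditions: iBu2AlH, CH2Cl2, −78 °C; aq. KNaC4H4O6
Reagents that add atoms: none
Why: Partial hydride reduction of the γ-lactone stops at the aluminium hemiacetal at −78 °C, giving the lactol (anomers) with the four bought stereocentres untouched.

**Step 2**
Reactants: 2 sclareolide lactol
Product: 4 tricyclic enol ether, via lactol mesylate 3 (not isolated)
Conditions: MsCl, Et3N, CH2Cl2, −40 → 40 °C
Reagents that add atoms: none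
Why: Lactol dehydration (the furanoid-glycal method): the anomeric mesylate ionises and Et3N removes the C11 proton to give the 2,3-dihydrofuran.

**Step 3**
Reactants: 4 tricyclic enol ether
Product: 7 drim-8-en-11-al, via ozonide 5 (not isolated), via formyloxy aldehyde 6 (not isolated)
Conditions: O3, CH2Cl2, −78 °C; Me2S; then DBU, 0 → 25 °C
Reagents that add atoms: ozone, [O-][O+]=O
Why: Ozonolysis of the enol ether cuts out C12 (left as the 8α-formate) and E1cB β-elimination of formate from the β-acyloxy aldehyde gives the conjugated tetrasubstituted enal, with C5 and C10 unaffected.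

**Step 4**
Reactants: 7 drim-8-en-11-al
Product: 8 drim-8-en-11-ol
Conditions: NaBH4, CeCl3·7H2O, MeOH, 0 °C
Reagents that add atoms: none
Why: Luche 1,2-reduction of the hindered enal gives the primary allylic alcohol needed for the rearrangement.

**Step 5**
Reactants: 8 drim-8-en-11-ol; 9 diethylphosphonoacetic acid
Product: 10 drimenyl phosphonoacetate
Conditions: DCC, DMAP (cat.), CH2Cl2, 0 → 25 °C
Reagents that add atoms: none
Why: Steglich esterification of the primary allylic alcohol leaves the tetrasubstituted alkene untouched.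

**Step 6**
Reactants: 10 drimenyl phosphonoacetate; 11 1,3-bis(TBSO)propan-2-one
Product: 12 bis-silyloxy enoate
Conditions: NaH, THF, 0 → 25 °C
Reagents that add atoms: none
Why: Horner–Wadsworth–Emmons olefination of the symmetric ketone gives a single enoate because both β-substituents are identical.

**Step 7**
Reactants: 12 bis-silyloxy enoate
Product: 14 deconjugated ester, via lithium dienolate 13 (not isolated)
Conditions: LiN(iPr)2, THF/DMPU, −78 °C; AcOH, −78 °C
Reagents that add atoms: none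
Why: γ-Deprotonation to the extended dienolate and kinetic α-protonation (deconjugation) turn one silyloxymethyl arm into a silyl enol ether, which raises C16 to the aldehyde level and places its oxygen cis to C14 (the less crowded side).

**Step 8**
Reactants: 14 deconjugated ester
Product: 17 Claisen alcohol, via silyl ketene acetal 15 (not isolated), via trimethylsilyl ester 16 (not isolated)
Conditions: LiN(iPr)2, THF, −78 °C; Me3SiCl, Et3N; −78 → 66 °C; then LiAlH4, 0 °C
Reagents that add atoms: none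
Why: Ireland–Claisen [3,3]-sigmatropic rearrangement: the kinetic E(O) enolate gives the ketene acetal with C13 cis to the allylic oxygen, which reacts through a chair on the α face of C8=C9 (anti to the axial C10 methyl), forging C8–C14 with 8β-methyl and 14S, and the silyl ester is reduced in the same flask.

**Step 9**
Reactants: 17 Claisen alcohol
Product: 19 11,15-diol, via bis-borane adduct 18 (not isolated)
Conditions: 9-BBN, THF, 0 → 60 °C; then aq. NaOAc, H2O2, 0 → 25 °C
Reagents that add atoms: hydrogen peroxide, OO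
Why: Anti-Markovnikov hydroboration–oxidation of the exocyclic alkene delivers hydrogen to C9 from the α face (the β face is blocked by the axial methyls on C8 and C10), setting 9α-H, while the silyl enol ether is spared because boron would have to add to fully substituted C13.

**Step 10**
Reactants: 19 11,15-diol
Product: 20 11,15-dialdehyde
Conditions: Dess–Martin periodinane, pyridine, CH2Cl2, 0 °C
Reagents that add atoms: none
Why: Buffered Dess–Martin oxidation converts both primary alcohols to aldehydes without base-mediated epimerisation at C9 or C14 and without touching the silyl ethers.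

**Step 11**
Reactants: 20 11,15-dialdehyde
Product: 22 silyl-protected acetoxy-dihydrofuran, via sulfonium lactolate 21 (not isolated)
Conditions: TASF, THF, −78 → −40 °C; then Ac2O, −78 → 0 °C
Reagents that add atoms: acetic anhydride, CC(=O)OC(C)=O
Why: Fluoride cleaves only the enol silyl ether, the naked enolate adds through oxygen to the C15 aldehyde (5-exo; carbon attack would need a three-membered ring) and the equilibrating lactolate is acetylated anti to the C14 substituent, closing ring D and setting 15R.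

**Step 12**
Reactants: 22 silyl-protected acetoxy-dihydrofuran
Product: 24 target, via primary alcohol 23 (not isolated)
Conditions: HF·pyridine, pyridine, THF, 0 °C; then Ac2O, DMAP, 0 → 25 °C
Reagents that add atoms: acetic anhydride, CC(=O)OC(C)=O
Why: Pyridine-buffered fluoride desilylation of the primary silyl ether followed by acetylation completes the diacetate under conditions chosen to be too mild to ionise the acetoxy acetal.

**Compound list**
1 | (+)-sclareolide, (3aR,5aS,9aS,9bR)-3a,6,6,9a-tetramethyldecahydronaphtho[2,1-b]furan-2(1H)-one | O=C3O[C@]1(C)CC[C@H]2C(C)(C)CCC[C@]2(C)[C@H]1C3 | starting material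
2 | sclareolide lactol (C12 anomers) | OC3O[C@]1(C)CC[C@H]2C(C)(C)CCC[C@]2(C)[C@H]1C3 | intermediate
3 | lactol mesylate (C12 anomers) | CS(=O)(=O)OC3O[C@]1(C)CC[C@H]2C(C)(C)CCC[C@]2(C)[C@H]1C3 | intermediate
4 | tricyclic enol ether, (3aR,5aS,9aS,9bR)-3a,6,6,9a-tetramethyl-3a,4,5,5a,6,7,8,9,9a,9b-decahydronaphtho[2,1-b]furan | C1=CO[C@]2(C)CC[C@H]3C(C)(C)CCC[C@]3(C)[C@@H]12 | intermediate
5 | ozonide of 4 (1,2,4-trioxolane on C11 and C12, diastereomers) | C34O[C@]1(C)CC[C@H]2C(C)(C)CCC[C@]2(C)[C@H]1C(OO3)O4 | intermediate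
6 | 8α-formyloxydriman-11-al (9α-H) | O=CO[C@]1(C)CC[C@H]2C(C)(C)CCC[C@]2(C)[C@H]1C=O | intermediate
7 | drim-8-en-11-al, (4aS,8aS)-2,5,5,8a-tetramethyl-3,4,4a,5,6,7,8,8a-octahydronaphthalene-1-carbaldehyde | O=CC1=C(C)CC[C@H]2C(C)(C)CCC[C@]12C | intermediate
8 | drim-8-en-11-ol | OCC1=C(C)CC[C@H]2C(C)(C)CCC[C@]12C | intermediate
9 | diethylphosphonoacetic acid | CCOP(=O)(OCC)CC(=O)O | starting material
10 | drim-8-en-11-yl (diethoxyphosphoryl)acetate | CCOP(=O)(OCC)CC(=O)OCC1=C(C)CC[C@H]2C(C)(C)CCC[C@]12C | intermediate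
11 | 1,3-bis(tert-butyldimethylsilyloxy)propan-2-one | CC(C)(C)[Si](C)(C)OCC(=O)CO[Si](C)(C)C(C)(C)C | starting material
12 | drim-8-en-11-yl 4-(TBSO)-3-(TBSO-methyl)but-2-enoate | O=C(C=C(CO[Si](C)(C)C(C)(C)C)CO[Si](C)(C)C(C)(C)C)OCC1=C(C)CC[C@H]2C(C)(C)CCC[C@]12C | intermediate
13 | lithium dienolate of 12 (O–Li cis to C13; C16–OTBS cis to C14) | [Li+].[O-]/C(OCC1=C(C)CC[C@H]2C(C)(C)CCC[C@]12C)=C\C(CO[Si](C)(C)C(C)(C)C)=C/O[Si](C)(C)C(C)(C)C | intermediate
14 | drim-8-en-11-yl (E)-4-(TBSO)-3-(TBSO-methyl)but-3-enoate | O=C(C/C(CO[Si](C)(C)C(C)(C)C)=C\O[Si](C)(C)C(C)(C)C)OCC1=C(C)CC[C@H]2C(C)(C)CCC[C@]12C | intermediate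
15 | O-trimethylsilyl ketene acetal of 14 (C13 cis to the drimenyloxy oxygen) | C[Si](C)(C)O/C(OCC1=C(C)CC[C@H]2C(C)(C)CCC[C@]12C)=C/C(CO[Si](C)(C)C(C)(C)C)=C\O[Si](C)(C)C(C)(C)C | intermediate
16 | trimethylsilyl (2S,3E)-2-(drim-9(11)-en-8α-yl)-4-(TBSO)-3-(TBSO-methyl)but-3-enoate | C[Si](C)(C)OC(=O)[C@H](/C(CO[Si](C)(C)C(C)(C)C)=C\O[Si](C)(C)C(C)(C)C)[C@]1(C)CC[C@H]2C(C)(C)CCC[C@]2(C)C1=C | intermediate
17 | (2S,3E)-2-(drim-9(11)-en-8α-yl)-4-(TBSO)-3-(TBSO-methyl)but-3-en-1-ol | OC[C@H](/C(CO[Si](C)(C)C(C)(C)C)=C\O[Si](C)(C)C(C)(C)C)[C@]1(C)CC[C@H]2C(C)(C)CCC[C@]2(C)C1=C | intermediate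
18 | bis-borane adduct of 17: C11–B and C15–O–B, each boron being 9-borabicyclo[3.3.1]nonan-9-yl (9α-H) | C(OB3C4CCCC3CCC4)[C@H](/C(CO[Si](C)(C)C(C)(C)C)=C\O[Si](C)(C)C(C)(C)C)[C@]1(C)CC[C@H]2C(C)(C)CCC[C@]2(C)[C@H]1CB5C6CCCC5CCC6 | intermediate
19 | (2S,3E)-2-(11-hydroxydriman-8α-yl)-4-(TBSO)-3-(TBSO-methyl)but-3-en-1-ol (9α-H) | OC[C@H](/C(CO[Si](C)(C)C(C)(C)C)=C\O[Si](C)(C)C(C)(C)C)[C@]1(C)CC[C@H]2C(C)(C)CCC[C@]2(C)[C@H]1CO | intermediate
20 | (2S,3E)-2-(11-oxodriman-8α-yl)-4-(TBSO)-3-(TBSO-methyl)but-3-enal | O=C[C@H](/C(CO[Si](C)(C)C(C)(C)C)=C\O[Si](C)(C)C(C)(C)C)[C@]1(C)CC[C@H]2C(C)(C)CCC[C@]2(C)[C@H]1C=O | intermediate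
21 | tris(dimethylamino)sulfonium salt of the C15 lactolate (2-oxido analogue of 22, oxygen trans to the C14 substituent) | CC(C)(C)[Si](C)(C)OCC1=CO[C@H]([O-])[C@H]1[C@]1(C)CC[C@H]2C(C)(C)CCC[C@]2(C)[C@H]1C=O.CN(C)[S+](N(C)C)N(C)C | intermediate
22 | (2R,3S)-3-(11-oxodriman-8α-yl)-4-(TBSO-methyl)-2,3-dihydrofuran-2-yl acetate | CC(C)(C)[Si](C)(C)OCC1=CO[C@H](OC(C)=O)[C@H]1[C@]1(C)CC[C@H]2C(C)(C)CCC[C@]2(C)[C@H]1C=O | intermediate
23 | (2R,3S)-4-(hydroxymethyl)-3-(11-oxodriman-8α-yl)-2,3-dihydrofuran-2-yl acetate | OCC1=CO[C@H](OC(C)=O)[C@H]1[C@]1(C)CC[C@H]2C(C)(C)CCC[C@]2(C)[C@H]1C=O | intermediate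
24 | CNP0170308.1, (2R,3S)-4-(acetoxymethyl)-3-[(1R,2R,4aS,8aS)-1-formyl-2,5,5,8a-tetramethyldecahydronaphthalen-2-yl]-2,3-dihydrofuran-2-yl acetate | CC(=O)OCC1=CO[C@H](OC(C)=O)[C@H]1[C@]1(C)CC[C@H]2C(C)(C)CCC[C@]2(C)[C@H]1C=O | target

**Step count and risks**
Total: 12 steps. Longest linear sequence: 12 steps (1 → 24); 9 and 11 are bought.

The three steps most likely to fail are steps 8, 9 and 11.

Step 8 forms a quaternary centre next to a tertiary one, and the C14 configuration rests on the E(O) enolate geometry; the wrong geometry would give the C14 epimer. The fallback is an Eschenmoser amide-acetal Claisen, in which A(1,3) strain rather than kinetic enolisation fixes the ketene N,O-acetal geometry (C13 cis to the allylic oxygen). It sets out from 8 and comes back at 17. Ketone 11 and diethyl [2-(dimethylamino)-2-oxoethyl]phosphonate (NaH, THF) give the N,N-dimethyl enamide F1. MeOTf followed by NaOMe in MeOH gives its dimethyl acetal F2. Heating 8 with the amide acetal F2 in xylene at 140 °C, with removal of MeOH, passes through the dienyl N,O-ketene acetal to the rearranged amide F3. LiNH2BH3 in THF at 0 °C reduces the rearranged amide F3 to 17.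

Step 9 must hydroborate an alkene flanked by two quaternary carbons while a silyl enol ether survives. The fallback removes the selectivity problem by carrying C16 as a plain 1,1-disubstituted alkene and hydroborating both alkenes. It sets out from 8 and comes back at 22. Itaconic anhydride with DMAP opens at the unconjugated carbonyl to the hemi-ester F4. BH3·SMe2 reduces only the free acid to the hydroxy ester F5, which is silylated at once (TBSCl, imidazole) to the silyl ether F6. The protocol of step 8 converts it to the diene alcohol F7. BH3·THF followed by NaOH/H2O2 gives the triol F8 (C13 epimers, which converge). DMSO, (COCl)2 and Et3N give the trialdehyde F9. Ac2O, Et3N and DMAP enolise its C16 aldehyde reversibly; the enol oxygen closes on C15 and the lactol is acetylated, giving 22.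

Step 11 is the least precedented: the free enolate may add through carbon to the C11 aldehyde (a five-membered aldol) or be O-acetylated before it closes. The fallback closes ring D before C11 is oxidised and brings C11 in last. It sets out from 17 and comes back at 24. Dess–Martin oxidation (pyridine buffer) gives the mono-aldehyde F10. TASF followed by Ac2O gives the acetoxy-dihydrofuran F11, now with no second aldehyde present. HF·pyridine followed by Ac2O gives the diacetate F12. 9-BBN followed by NaBO3·4H2O gives the C11 alcohol F13; boron cannot add to the fully substituted C13 of the ring enol ether. Dess–Martin oxidation gives 24.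

**Further compounds**
F1 | step 8 | N,N-dimethyl-4-(TBSO)-3-(TBSO-methyl)but-2-enamide | CN(C)C(=O)C=C(CO[Si](C)(C)C(C)(C)C)CO[Si](C)(C)C(C)(C)C
F2 | step 8 | 1,1-dimethoxy-N,N-dimethyl-4-(TBSO)-3-(TBSO-methyl)but-2-en-1-amine | CN(C)C(OC)(OC)C=C(CO[Si](C)(C)C(C)(C)C)CO[Si](C)(C)C(C)(C)C
F3 | step 8 | (2S,3E)-2-(drim-9(11)-en-8α-yl)-N,N-dimethyl-4-(TBSO)-3-(TBSO-methyl)but-3-enamide | CN(C)C(=O)[C@H](/C(CO[Si](C)(C)C(C)(C)C)=C\O[Si](C)(C)C(C)(C)C)[C@]1(C)CC[C@H]2C(C)(C)CCC[C@]2(C)C1=C
F4 | step 9 | drim-8-en-11-yl hydrogen itaconate (ester at the unconjugated carboxyl) | OC(=O)C(=C)CC(=O)OCC1=C(C)CC[C@H]2C(C)(C)CCC[C@]12C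
F5 | step 9 | drim-8-en-11-yl 3-(hydroxymethyl)but-3-enoate | OCC(=C)CC(=O)OCC1=C(C)CC[C@H]2C(C)(C)CCC[C@]12C
F6 | step 9 | drim-8-en-11-yl 3-(TBSO-methyl)but-3-enoate | CC(C)(C)[Si](C)(C)OCC(=C)CC(=O)OCC1=C(C)CC[C@H]2C(C)(C)CCC[C@]12C
F7 | step 9 | (2S)-2-(drim-9(11)-en-8α-yl)-3-(TBSO-methyl)but-3-en-1-ol | OC[C@H](C(=C)CO[Si](C)(C)C(C)(C)C)[C@]1(C)CC[C@H]2C(C)(C)CCC[C@]2(C)C1=C
F8 | step 9 | 2-(11-hydroxydriman-8α-yl)-3-(TBSO-methyl)butane-1,4-diol (C14 as in 19, C13 epimers) | OC[C@H](C(CO)CO[Si](C)(C)C(C)(C)C)[C@]1(C)CC[C@H]2C(C)(C)CCC[C@]2(C)[C@H]1CO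
F9 | step 9 | 2-(11-oxodriman-8α-yl)-3-(TBSO-methyl)butanedial (C14 as in 20, C13 epimers) | O=C[C@H](C(C=O)CO[Si](C)(C)C(C)(C)C)[C@]1(C)CC[C@H]2C(C)(C)CCC[C@]2(C)[C@H]1C=O
F10 | step 11 | (2S,3E)-2-(drim-9(11)-en-8α-yl)-4-(TBSO)-3-(TBSO-methyl)but-3-enal | O=C[C@H](/C(CO[Si](C)(C)C(C)(C)C)=C\O[Si](C)(C)C(C)(C)C)[C@]1(C)CC[C@H]2C(C)(C)CCC[C@]2(C)C1=C
F11 | step 11 | (2R,3S)-3-(drim-9(11)-en-8α-yl)-4-(TBSO-methyl)-2,3-dihydrofuran-2-yl acetate | CC(C)(C)[Si](C)(C)OCC1=CO[C@H](OC(C)=O)[C@H]1[C@]1(C)CC[C@H]2C(C)(C)CCC[C@]2(C)C1=C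
F12 | step 11 | (2R,3S)-4-(acetoxymethyl)-3-(drim-9(11)-en-8α-yl)-2,3-dihydrofuran-2-yl acetate | CC(=O)OCC1=CO[C@H](OC(C)=O)[C@H]1[C@]1(C)CC[C@H]2C(C)(C)CCC[C@]2(C)C1=C
F13 | step 11 | (2R,3S)-4-(acetoxymethyl)-3-(11-hydroxydriman-8α-yl)-2,3-dihydrofuran-2-yl acetate | CC(=O)OCC1=CO[C@H](OC(C)=O)[C@H]1[C@]1(C)CC[C@H]2C(C)(C)CCC[C@]2(C)[C@H]1CO
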